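All runs are simulated with constants of no real substance, and the scatter is random.

- Cedar still holds 85.7% of its J at its last reading, 12.0 min, and that leftover is where I start.

the same everywhere: X 2.5 mM

| charge | J | E | remark | time |
|---|---|---|---|---|
| cedar | 0.10 M | 0.11 M | run made earlier |  |
| birch | 0.20 M | 0.11 M | run made earlier |  |
| grey | 0.10 M | 0.110 M (in portions, 5, over 15 min) | first portion at the start, last at 15 min | 20 min |
| amber | 0.10 M (fed, over 15 min) | 0.110 M | all else is in the flask from the start; the feed brings no volume worth counting | 20 min |
| blue | 0.10 M | 0.110 M | everything together at the start | 20 min |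
| ochre | 0.10 M | 0.110 M (fed, over 15 min) | all else is in the flask from the start; the feed brings no volume worth counting | 20 min |

- cedar (time / min: G / %): 1.00: 2.1; 1.50: 2.0; 2.50: 3.7; 4.00: 5.4; 8.00: 11.5; 12.0: 14.3
- birch (time / min: G / %): 0.250: 1.3; 0.833: 1.8; 1.33: 2.3; 2.00: 3.9; 3.00: 4.9; 4.00: 6.1

(scatter of a reading: 0.5 percentage points)

- the flask that comes out highest in amount of G, in percent of the J charged, or "all alike" when all lie within 1.5 percentage points (grey / amber / blue / ochre / all alike)
- G at the end, in percent of the J charged, grey
- G at the end, in percent of the J charged, amber
- G at the end, in percent of the J charged, blue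
- G at the end, in percent of the J charged, ochre

- what may be going on: J + E + X -> X + G; E -> Z; X <-> L

- Birch, with J doubled, reads 6.1% at 4.00 min against cedar's 5.4% at 4.00 min; with a scatter of 0.5 percentage points on each, the two percentages agree, so I read the rate as first order in J.
- I take first order in E and in X from the proposed step J + E + X -> X + G, though these runs don't test it.
- Cedar's slope from 1.00 min to 8.00 min gives τ, the pseudo-first-order time of J at the charged amounts: 74.5 min. It is longer than the run, so G should grow roughly in step with how much reagent has been delivered.
- Ochre looks nearly the same as cedar, with the same charges, but its E arrives over 15 min, and during that feed the delivered E averages half its charge.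
- So I count M = 12.5 min, the full-charge minutes, which are the run time weighted by the delivered fraction.
- Amber's J feed gives the same M. Grey's 5 portions, 3.75 min apart, also average half over the feed, so grey has that M too.
- Blue is cedar carried on for the whole 20 min. Extending cedar's last slope puts blue near 19.9%.
- The fed flasks get 0.625 of that, 12.4%, while M itself is close to cedar's 12.0 min, where cedar reads 14.3%. I commit to that range for grey, amber and ochre, with blue first.
- The forecast names blue, with blue 20%, grey 13.2%, amber 11.7% and ochre 12.3%: "Starving either reagent early costs far more than the reduced E loss saves."
- The flasks give blue first: blue 20.6%, grey 13.6%, amber 12.8%, ochre 13.7%.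

    J + E + X → X + G (k = 69.0 M⁻² min⁻¹)
    E → Z (k = 0.0110 min⁻¹)
    X ⇌ L (K = 0.420, k = 0.0870 min⁻¹)

- Against blue, ochre stands at 0.665 and amber at 0.621, beside the 0.625 from M. In amber at 9.09 min, the main step alone has a half-life of J of 58 min, longer than the run, while E goes to Z 1.5 times as fast as it goes into G. A neighbouring flask is amber with 0.010 M of X, so τ becomes 18.6 min and M over τ gives 67.2%, but that neighbouring flask ends at 36.3% with 50% of its charged E still there.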